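Ring B of the target (C5–C6–C7–C8–C1–C9 in bicyclo[3.3.1]nonane numbering, C9 being the bridging ketone) is a cyclohexanone whose carbonyl C9 and side-chain carbon C7 stand 1,4, with the gem-dimethyl carbon C8 between C7 and C1. That is the retron of a 2-siloxydiene Diels–Alder reaction. A mesityl-oxide-derived diene, C5=C9(OTIPS)–C1=C8Me2, and a chiral acrylimide (C6=C7) are joined in one operation, which forms C5–C6 and C7–C8, the quaternary C8, the C7 stereocentre that later controls C1 and C5, and a regiodefined C9=C1 enol ether. Ring A is then closed by Effenberger annulation; the C5 side chain and the aroyl group follow by directed lithiations.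

Key step: step 3

Remark: in the Why lines atom numbers are those of the final bicyclic core (bridgeheads C1 and C5, gem-dimethyl C8, bridging carbonyl C9; ring A = C1–C2–C3–C4–C5–C9, ring B = C5–C6–C7–C8–C1–C9), also for monocyclic precursors; enols are drawn as one tautomer, and CIP descriptors refer to the tautomer drawn.

Step 1
Reactants: 1 4-methylpent-3-en-2-one (mesityl oxide)
Product: 3 4-methyl-2-[(triisopropylsilyl)oxy]penta-1,3-diene, via lithium dienolate 2 (not isolated)
Conditions: LiN(iPr)2 (LDA), THF, −78 °C; then TIPSOTf, −78 → 0 °C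
Reagents that add atoms: triisopropylsilyl trifluoromethanesulfonate, CC(C)[Si](C(C)C)(C(C)C)OS(=O)(=O)C(F)(F)F
Why: Kinetic deprotonation of the methyl ketone gives the cross-conjugated dienolate, which is O-silylated (silyl enol ether formation); no stereocentre is formed.

Step 2
Reactants: 4 (4S)-4-benzyl-1,3-oxazolidin-2-one; 5 acryloyl chloride
Product: 7 (4S)-3-acryloyl-4-benzyl-1,3-oxazolidin-2-one, via lithium oxazolidinide 6 (not isolated)
Conditions: n-BuLi, THF, −78 °C; then 5, −78 → 0 °C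
Reagents that add atoms: none
Why: N-acylation of the lithiated oxazolidinone auxiliary; the stereocentre of 4 is not touched.

Step 3
Reactants: 3 4-methyl-2-[(triisopropylsilyl)oxy]penta-1,3-diene; 7 (4S)-3-acryloyl-4-benzyl-1,3-oxazolidin-2-one
Product: 8 (4S)-4-benzyl-3-{[(1R)-2,2-dimethyl-4-[(triisopropylsilyl)oxy]cyclohex-3-en-1-yl]carbonyl}-1,3-oxazolidin-2-one
Conditions: Et2AlCl (1.4 equiv), CH2Cl2, −78 °C; quench with Et3N then aq NaHCO3
Reagents that add atoms: none
Why: Et2AlCl converts the imide into a cationic bidentate aluminium chelate with an s-cis acryloyl unit, to which the electron-rich 2-siloxydiene adds in a strongly asynchronous [4+2] cycloaddition: C5–C6 bonding (Mukaiyama–Michael-like) leads and C7–C8 bonding closes the ring onto the siloxyallyl cation terminus. The closest known reaction type is the oxazolidinone-auxiliary Diels–Alder reaction with aluminium Lewis acids, and Lewis-acid cycloadditions of hindered 4,4-disubstituted 2-siloxydienes that create a quaternary carbon at the diene terminus are established. Ring B closes as a six-membered ring in the [4+2] mode (6-endo at the second bond if the process is stepwise). C7 is the only new stereocentre and is set by the auxiliary: its benzyl group shields the Cα Re face of the chelate, so the diene should add to the Si face and give the R configuration. Regiochemistry (C5 to C6 and C8 to C7) follows from the siloxy group, which makes C5 the nucleophilic terminus and places the C9 oxygen and the C7 acyl group 1,4. Ring closure must outrun silyl transfer to an open-chain Michael adduct, which the bulky TIPS group and the low temperature should secure.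

Step 4
Reactants: 8 (4S)-4-benzyl-3-{[(1R)-2,2-dimethyl-4-[(triisopropylsilyl)oxy]cyclohex-3-en-1-yl]carbonyl}-1,3-oxazolidin-2-one
Product: 9 [(1R)-2,2-dimethyl-4-[(triisopropylsilyl)oxy]cyclohex-3-en-1-yl]methanol
Conditions: LiBH4, MeOH (1.1 equiv), THF, 0 °C
Reagents that add atoms: none
Why: Reductive cleavage of the N-acyl oxazolidinone by borohydride should release the primary alcohol and the recoverable auxiliary, leaving the silyl enol ether and C7 untouched.

Step 5
Reactants: 9 [(1R)-2,2-dimethyl-4-[(triisopropylsilyl)oxy]cyclohex-3-en-1-yl]methanol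
Product: 10 {[(4R)-4-(iodomethyl)-3,3-dimethylcyclohex-1-en-1-yl]oxy}triisopropylsilane
Conditions: PPh3, I2, imidazole (premixed), CH2Cl2, 0 °C
Reagents that add atoms: iodine, II
Why: Appel-type iodination of the primary alcohol (SN2 at CH2); premixing the phosphine and iodine keeps free iodine away from the enol ether.

Step 6
Reactants: 10 {[(4R)-4-(iodomethyl)-3,3-dimethylcyclohex-1-en-1-yl]oxy}triisopropylsilane; 11 1-bromo-2-methylprop-1-ene
Product: 13 {[(4S)-3,3-dimethyl-4-(3-methylbut-2-en-1-yl)cyclohex-1-en-1-yl]oxy}triisopropylsilane, via alkylzinc iodide 12 (not isolated)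
Conditions: Zn dust, LiCl, THF, 40 °C; then 11, Pd(PPh3)4 (5 mol %), THF, 50 °C
Reagents that add atoms: none
Why: Zinc insertion into the primary C–I bond and Negishi coupling with the alkenyl bromide under zerovalent palladium should build the C7 prenyl group without touching the stereocentre or the enol ether.

Step 7
Reactants: 13 {[(4S)-3,3-dimethyl-4-(3-methylbut-2-en-1-yl)cyclohex-1-en-1-yl]oxy}triisopropylsilane; 14 1-bromo-3-methylbut-2-ene (prenyl bromide)
Product: 16 (4S)-3,3-dimethyl-2,4-bis(3-methylbut-2-en-1-yl)cyclohexan-1-one (C2 epimers), via sulfonium enolate 15 (not isolated)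
Conditions: (Me2N)3S+ Me3SiF2− (TASF, 1.1 equiv), 14 (3 equiv), THF, −78 → 0 °C
Reagents that add atoms: none
Why: Fluoride cleavage of the silyl enol ether gives the regiodefined C9=C1 enolate, which is C-alkylated by the allylic bromide (regiospecific alkylation of a silyl enol ether through its naked enolate); the new C1 centre is inconsequential because C1 becomes planar again in step 9.

Step 8
Reactants: 16 (4S)-3,3-dimethyl-2,4-bis(3-methylbut-2-en-1-yl)cyclohexan-1-one (C2 epimers)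
Product: 18 tert-butyl{[(4R)-5,5-dimethyl-4,6-bis(3-methylbut-2-en-1-yl)cyclohex-1-en-1-yl]oxy}dimethylsilane, via lithium enolate 17 (not isolated)
Conditions: LiN(iPr)2 (LDA), THF, −78 °C; then TBSCl, DMPU, −78 → 0 °C
Reagents that add atoms: tert-butyldimethylsilyl chloride, CC(C)(C)[Si](C)(C)Cl
Why: Kinetic deprotonation should occur at the unhindered C5 methylene (C1–H is tertiary and neopentyl), and O-silylation gives the C9=C5 silyl enol ether.

Step 9
Reactants: 18 tert-butyl{[(4R)-5,5-dimethyl-4,6-bis(3-methylbut-2-en-1-yl)cyclohex-1-en-1-yl]oxy}dimethylsilane; 19 malonyl dichloride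
Product: 21 (1R,5S,7R)-4-hydroxy-8,8-dimethyl-1,7-bis(3-methylbut-2-en-1-yl)bicyclo[3.3.1]non-3-ene-2,9-dione, via keto acid chloride 20 (not isolated)
Conditions: Et2O, −20 → 20 °C; then aq KOH, BnEt3NCl
Reagents that add atoms: none
Why: Effenberger cyclisation: the enol ether is C-acylated at C5 and the second acyl chloride then acylates the C9=C1 enol intramolecularly to close ring A; because C5 stays epimerisable and C1 is planar, closure should occur on the face of ring B cis to C7–H (anti to the axial C8 methyl), leaving the C7 prenyl equatorial (exo) and so fixing C1 and C5 relative to C7.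

Step 10
Reactants: 21 (1R,5S,7R)-4-hydroxy-8,8-dimethyl-1,7-bis(3-methylbut-2-en-1-yl)bicyclo[3.3.1]non-3-ene-2,9-dione
Product: 22 (1R,5S,7R)-8,8-dimethyl-1,7-bis(3-methylbut-2-en-1-yl)-2-[2-(trimethylsilyl)ethoxy]bicyclo[3.3.1]non-2-ene-4,9-dione
Conditions: 2-(trimethylsilyl)ethanol, PPh3, DIAD, THF, 0 → 20 °C
Reagents that add atoms: 2-(trimethylsilyl)ethanol, C[Si](C)(C)CCO
Why: Mitsunobu O-alkylation of the acidic enol gives a fluoride-labile vinylogous ester; of the two regioisomers the one with the C4 carbonyl beside C5–H (22) is carried on and the other is returned to 21 with Bu4NF.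

Step 11
Reactants: 23 ethyl (2E)-3-methyl-4-oxobut-2-enoate; 24 allyltributylstannane
Product: 25 ethyl (2E,4S)-4-hydroxy-3-methylhepta-2,6-dienoate
Conditions: Ti(OiPr)4 (10 mol %), (S)-BINOL (20 mol %), 4 Å MS, CH2Cl2, −20 °C
Reagents that add atoms: none
Why: Keck asymmetric allylation should add the allyl group to the Si face of the aldehyde, chemoselectively over the ester, and so set the S carbinol centre under control of the (S)-BINOL titanium catalyst.

Step 12
Reactants: 25 ethyl (2E,4S)-4-hydroxy-3-methylhepta-2,6-dienoate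
Product: 26 ethyl (2E,4S)-4-[(tert-butyldimethylsilyl)oxy]-3-methylhepta-2,6-dienoate
Conditions: TBSCl, imidazole, DMF, 20 °C
Reagents that add atoms: tert-butyldimethylsilyl chloride, CC(C)(C)[Si](C)(C)Cl
Why: Silylation of the secondary alcohol gives an ether that survives the later amide bases and the malonyl-free endgame and is removed by fluoride at the end.

Step 13
Reactants: 26 ethyl (2E,4S)-4-[(tert-butyldimethylsilyl)oxy]-3-methylhepta-2,6-dienoate; 27 2-methylbut-2-ene
Product: 28 ethyl (2E,4S)-4-[(tert-butyldimethylsilyl)oxy]-3,7-dimethylocta-2,6-dienoate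
Conditions: second-generation Grubbs catalyst (5 mol %), 27 (excess), CH2Cl2, 40 °C
Reagents that add atoms: none
Why: Olefin cross-metathesis of the terminal alkene with 2-methylbut-2-ene should give the prenyl terminus, the trisubstituted electron-poor enoate alkene being inert.

Step 14
Reactants: 28 ethyl (2E,4S)-4-[(tert-butyldimethylsilyl)oxy]-3,7-dimethylocta-2,6-dienoate
Product: 29 (2E,4S)-4-[(tert-butyldimethylsilyl)oxy]-3,7-dimethylocta-2,6-dien-1-ol
Conditions: iBu2AlH (2.2 equiv), CH2Cl2, −78 °C; Rochelle salt work-up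
Reagents that add atoms: none
Why: 1,2-Reduction of the enoate by the aluminium hydride gives the allylic alcohol with the E geometry and the carbinol centre unchanged.

Step 15
Reactants: 29 (2E,4S)-4-[(tert-butyldimethylsilyl)oxy]-3,7-dimethylocta-2,6-dien-1-ol
Product: 30 {[(2E,4S)-1-bromo-3,7-dimethylocta-2,6-dien-4-yl]oxy}(tert-butyl)dimethylsilane
Conditions: CBr4, PPh3, CH2Cl2, 0 °C
Reagents that add atoms: carbon tetrabromide, BrC(Br)(Br)Br
Why: Appel bromination converts the primary allylic alcohol into the bromide by SN2 under neutral conditions that the silyl ether tolerates.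

Step 16
Reactants: 22 (1R,5S,7R)-8,8-dimethyl-1,7-bis(3-methylbut-2-en-1-yl)-2-[2-(trimethylsilyl)ethoxy]bicyclo[3.3.1]non-2-ene-4,9-dione; 30 {[(2E,4S)-1-bromo-3,7-dimethylocta-2,6-dien-4-yl]oxy}(tert-butyl)dimethylsilane
Product: 32 (1R,5S,7R)-5-[(2E,4S)-4-[(tert-butyldimethylsilyl)oxy]-3,7-dimethylocta-2,6-dien-1-yl]-8,8-dimethyl-1,7-bis(3-methylbut-2-en-1-yl)-2-[2-(trimethylsilyl)ethoxy]bicyclo[3.3.1]non-2-ene-4,9-dione, via bridgehead organolithium 31 (not isolated)
Conditions: LiN(iPr)2 (LDA, 1.2 equiv), THF, −78 °C; then 30, −78 → −40 °C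
Reagents that add atoms: none
Why: The amide base should remove the bridgehead C5–H, which lies between the C9 and C4 carbonyl groups (bridgehead lithiation of a bicyclo[3.3.1]nonane vinylogous ester), and the pyramidal carbanion is alkylated by SN2 at the primary allylic bromide with retention, the only geometry the bicycle allows.

Step 17
Reactants: 33 3,4-dihydroxybenzoic acid
Product: 34 tert-butyldimethylsilyl 3,4-bis[(tert-butyldimethylsilyl)oxy]benzoate
Conditions: TBSCl (3.5 equiv), imidazole, DMF, 20 °C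
Reagents that add atoms: tert-butyldimethylsilyl chloride, CC(C)(C)[Si](C)(C)Cl
Why: Exhaustive silylation protects both phenols and gives the silyl ester needed for neutral acid chloride formation.

Step 18
Reactants: 34 tert-butyldimethylsilyl 3,4-bis[(tert-butyldimethylsilyl)oxy]benzoate
Product: 35 3,4-bis[(tert-butyldimethylsilyl)oxy]benzoyl chloride
Conditions: (COCl)2, DMF (cat.), CH2Cl2, 0 → 20 °C
Reagents that add atoms: oxalyl chloride, O=C(Cl)C(Cl)=O
Why: The Vilsmeier-type chloride converts the silyl ester directly into the acid chloride without free HCl, so the aryl silyl ethers survive.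

Step 19
Reactants: 32 (1R,5S,7R)-5-[(2E,4S)-4-[(tert-butyldimethylsilyl)oxy]-3,7-dimethylocta-2,6-dien-1-yl]-8,8-dimethyl-1,7-bis(3-methylbut-2-en-1-yl)-2-[2-(trimethylsilyl)ethoxy]bicyclo[3.3.1]non-2-ene-4,9-dione; 35 3,4-bis[(tert-butyldimethylsilyl)oxy]benzoyl chloride
Product: 37 (1R,5R,7R)-3-{3,4-bis[(tert-butyldimethylsilyl)oxy]benzoyl}-5-[(2E,4S)-4-[(tert-butyldimethylsilyl)oxy]-3,7-dimethylocta-2,6-dien-1-yl]-8,8-dimethyl-1,7-bis(3-methylbut-2-en-1-yl)-2-[2-(trimethylsilyl)ethoxy]bicyclo[3.3.1]non-2-ene-4,9-dione, via C3 vinyllithium 36 (not isolated)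
Conditions: lithium 2,2,6,6-tetramethylpiperidide (LTMP), THF, −78 °C; then 35, −78 → −40 °C
Reagents that add atoms: none
Why: The hindered amide should lithiate the only remaining acidic site, the vinylic C3–H between C2 and C4 (α-lithiation of a vinylogous ester), and the vinyllithium is C-acylated by the aroyl chloride.

Step 20
Reactants: 37 (1R,5R,7R)-3-{3,4-bis[(tert-butyldimethylsilyl)oxy]benzoyl}-5-[(2E,4S)-4-[(tert-butyldimethylsilyl)oxy]-3,7-dimethylocta-2,6-dien-1-yl]-8,8-dimethyl-1,7-bis(3-methylbut-2-en-1-yl)-2-[2-(trimethylsilyl)ethoxy]bicyclo[3.3.1]non-2-ene-4,9-dione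
Product: 38 (1S,5S,7R)-3-(3,4-dihydroxybenzoyl)-4-hydroxy-5-[(2E,4S)-4-hydroxy-3,7-dimethylocta-2,6-dien-1-yl]-8,8-dimethyl-1,7-bis(3-methylbut-2-en-1-yl)bicyclo[3.3.1]non-3-ene-2,9-dione
Conditions: Bu4NF (6 equiv), THF, 0 → 40 °C, argon; AcOH quench
Reagents that add atoms: none
Why: Fluoride cleaves the two aryl and one alkyl silyl ethers and triggers β-elimination of the 2-(trimethylsilyl)ethyl group, releasing the enolised triketone without acid, so the prenyl groups and the allylic alcohol are not exposed to cyclisation conditions.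

Compound list
1 | 4-methylpent-3-en-2-one (mesityl oxide) | CC(C)=CC(C)=O | starting material
2 | lithium 4-methylpenta-1,3-dien-2-olate | [Li]OC(=C)C=C(C)C | intermediate
3 | 4-methyl-2-[(triisopropylsilyl)oxy]penta-1,3-diene | CC(C)=CC(=C)O[Si](C(C)C)(C(C)C)C(C)C | intermediate
4 | (4S)-4-benzyl-1,3-oxazolidin-2-one | O=C1N[C@@H](Cc2ccccc2)CO1 | starting material
5 | acryloyl chloride | C=CC(Cl)=O | starting material
6 | N-lithio-(4S)-4-benzyl-1,3-oxazolidin-2-one | [Li]N1[C@@H](Cc2ccccc2)COC1=O | intermediate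
7 | (4S)-3-acryloyl-4-benzyl-1,3-oxazolidin-2-one | C=CC(=O)N1[C@@H](Cc2ccccc2)COC1=O | intermediate
8 | (4S)-4-benzyl-3-{[(1R)-2,2-dimethyl-4-[(triisopropylsilyl)oxy]cyclohex-3-en-1-yl]carbonyl}-1,3-oxazolidin-2-one | O=C([C@@H]1CCC(O[Si](C(C)C)(C(C)C)C(C)C)=CC1(C)C)N1[C@@H](Cc2ccccc2)COC1=O | intermediate
9 | [(1R)-2,2-dimethyl-4-[(triisopropylsilyl)oxy]cyclohex-3-en-1-yl]methanol | OC[C@@H]1CCC(O[Si](C(C)C)(C(C)C)C(C)C)=CC1(C)C | intermediate
10 | {[(4R)-4-(iodomethyl)-3,3-dimethylcyclohex-1-en-1-yl]oxy}triisopropylsilane | IC[C@@H]1CCC(O[Si](C(C)C)(C(C)C)C(C)C)=CC1(C)C | intermediate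
11 | 1-bromo-2-methylprop-1-ene | BrC=C(C)C | starting material
12 | {[(1R)-2,2-dimethyl-4-[(triisopropylsilyl)oxy]cyclohex-3-en-1-yl]methyl}zinc iodide | I[Zn]C[C@@H]1CCC(O[Si](C(C)C)(C(C)C)C(C)C)=CC1(C)C | intermediate
13 | {[(4S)-3,3-dimethyl-4-(3-methylbut-2-en-1-yl)cyclohex-1-en-1-yl]oxy}triisopropylsilane | CC(C)=CC[C@@H]1CCC(O[Si](C(C)C)(C(C)C)C(C)C)=CC1(C)C | intermediate
14 | 1-bromo-3-methylbut-2-ene (prenyl bromide) | CC(C)=CCBr | starting material
15 | tris(dimethylamino)sulfonium (4S)-3,3-dimethyl-4-(3-methylbut-2-en-1-yl)cyclohex-1-en-1-olate | CC(C)=CC[C@@H]1CCC([O-])=CC1(C)C.CN(C)[S+](N(C)C)N(C)C | intermediate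
16 | (4S)-3,3-dimethyl-2,4-bis(3-methylbut-2-en-1-yl)cyclohexan-1-one (C2 epimers) | CC(C)=CC[C@@H]1CCC(=O)C(CC=C(C)C)C1(C)C | intermediate
17 | lithium (4R)-5,5-dimethyl-4,6-bis(3-methylbut-2-en-1-yl)cyclohex-1-en-1-olate (C6 epimers) | CC(C)=CC[C@@H]1CC=C(O[Li])C(CC=C(C)C)C1(C)C | intermediate
18 | tert-butyl{[(4R)-5,5-dimethyl-4,6-bis(3-methylbut-2-en-1-yl)cyclohex-1-en-1-yl]oxy}dimethylsilane (C6 epimers) | CC(C)=CC[C@@H]1CC=C(O[Si](C)(C)C(C)(C)C)C(CC=C(C)C)C1(C)C | intermediate
19 | malonyl dichloride | O=C(Cl)CC(Cl)=O | starting material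
20 | 3-[(5R)-4,4-dimethyl-3,5-bis(3-methylbut-2-en-1-yl)-2-oxocyclohexyl]-3-oxopropanoyl chloride (C1 and C3 epimers) | CC(C)=CC[C@@H]1CC(C(=O)CC(Cl)=O)C(=O)C(CC=C(C)C)C1(C)C | intermediate
21 | (1R,5S,7R)-4-hydroxy-8,8-dimethyl-1,7-bis(3-methylbut-2-en-1-yl)bicyclo[3.3.1]non-3-ene-2,9-dione | CC(C)=CC[C@@H]1C[C@@H]2C(=O)[C@@](CC=C(C)C)(C(=O)C=C2O)C1(C)C | intermediate
22 | (1R,5S,7R)-8,8-dimethyl-1,7-bis(3-methylbut-2-en-1-yl)-2-[2-(trimethylsilyl)ethoxy]bicyclo[3.3.1]non-2-ene-4,9-dione | CC(C)=CC[C@@H]1C[C@@H]2C(=O)[C@@](CC=C(C)C)(C(OCC[Si](C)(C)C)=CC2=O)C1(C)C | intermediate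
23 | ethyl (2E)-3-methyl-4-oxobut-2-enoate | CCOC(=O)/C=C(\C)C=O | starting material
24 | allyltributylstannane | C=CC[Sn](CCCC)(CCCC)CCCC | starting material
25 | ethyl (2E,4S)-4-hydroxy-3-methylhepta-2,6-dienoate | CCOC(=O)/C=C(\C)[C@@H](O)CC=C | intermediate
26 | ethyl (2E,4S)-4-[(tert-butyldimethylsilyl)oxy]-3-methylhepta-2,6-dienoate | CCOC(=O)/C=C(\C)[C@@H](O[Si](C)(C)C(C)(C)C)CC=C | intermediate
27 | 2-methylbut-2-ene | CC=C(C)C | starting material
28 | ethyl (2E,4S)-4-[(tert-butyldimethylsilyl)oxy]-3,7-dimethylocta-2,6-dienoate | CCOC(=O)/C=C(\C)[C@@H](O[Si](C)(C)C(C)(C)C)CC=C(C)C | intermediate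
29 | (2E,4S)-4-[(tert-butyldimethylsilyl)oxy]-3,7-dimethylocta-2,6-dien-1-ol | OC/C=C(\C)[C@@H](O[Si](C)(C)C(C)(C)C)CC=C(C)C | intermediate
30 | {[(2E,4S)-1-bromo-3,7-dimethylocta-2,6-dien-4-yl]oxy}(tert-butyl)dimethylsilane | BrC/C=C(\C)[C@@H](O[Si](C)(C)C(C)(C)C)CC=C(C)C | intermediate
31 | C5-lithio derivative of 22 | CC(C)=CC[C@@H]1C[C@]2([Li])C(=O)[C@@](CC=C(C)C)(C(OCC[Si](C)(C)C)=CC2=O)C1(C)C | intermediate
32 | (1R,5S,7R)-5-[(2E,4S)-4-[(tert-butyldimethylsilyl)oxy]-3,7-dimethylocta-2,6-dien-1-yl]-8,8-dimethyl-1,7-bis(3-methylbut-2-en-1-yl)-2-[2-(trimethylsilyl)ethoxy]bicyclo[3.3.1]non-2-ene-4,9-dione | CC(C)=CC[C@@H]1C[C@]2(C/C=C(\C)[C@@H](O[Si](C)(C)C(C)(C)C)CC=C(C)C)C(=O)[C@@](CC=C(C)C)(C(OCC[Si](C)(C)C)=CC2=O)C1(C)C | intermediate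
33 | 3,4-dihydroxybenzoic acid | O=C(O)c1ccc(O)c(O)c1 | starting material
34 | tert-butyldimethylsilyl 3,4-bis[(tert-butyldimethylsilyl)oxy]benzoate | CC(C)(C)[Si](C)(C)OC(=O)c1ccc(O[Si](C)(C)C(C)(C)C)c(O[Si](C)(C)C(C)(C)C)c1 | intermediate
35 | 3,4-bis[(tert-butyldimethylsilyl)oxy]benzoyl chloride | O=C(Cl)c1ccc(O[Si](C)(C)C(C)(C)C)c(O[Si](C)(C)C(C)(C)C)c1 | intermediate
36 | C3-lithio derivative of 32 | CC(C)=CC[C@@H]1C[C@]2(C/C=C(\C)[C@@H](O[Si](C)(C)C(C)(C)C)CC=C(C)C)C(=O)[C@@](CC=C(C)C)(C(OCC[Si](C)(C)C)=C([Li])C2=O)C1(C)C | intermediate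
37 | (1R,5R,7R)-3-{3,4-bis[(tert-butyldimethylsilyl)oxy]benzoyl}-5-[(2E,4S)-4-[(tert-butyldimethylsilyl)oxy]-3,7-dimethylocta-2,6-dien-1-yl]-8,8-dimethyl-1,7-bis(3-methylbut-2-en-1-yl)-2-[2-(trimethylsilyl)ethoxy]bicyclo[3.3.1]non-2-ene-4,9-dione | CC(C)=CC[C@@H]1C[C@]2(C/C=C(\C)[C@@H](O[Si](C)(C)C(C)(C)C)CC=C(C)C)C(=O)[C@@](CC=C(C)C)(C(OCC[Si](C)(C)C)=C(C(=O)c3ccc(O[Si](C)(C)C(C)(C)C)c(O[Si](C)(C)C(C)(C)C)c3)C2=O)C1(C)C | intermediate
38 | (1S,5S,7R)-3-(3,4-dihydroxybenzoyl)-4-hydroxy-5-[(2E,4S)-4-hydroxy-3,7-dimethylocta-2,6-dien-1-yl]-8,8-dimethyl-1,7-bis(3-methylbut-2-en-1-yl)bicyclo[3.3.1]non-3-ene-2,9-dione | CC(C)=CC[C@@H]1C[C@]2(C/C=C(\C)[C@@H](O)CC=C(C)C)C(=O)[C@@](CC=C(C)C)(C(=O)C(C(=O)c3ccc(O)c(O)c3)=C2O)C1(C)C | target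

Total step count: 20 (main line 12, dienophile 1, side-chain bromide 5, aroyl chloride 2).
Longest linear sequence: 12 steps (steps 1, 3, 4, 5, 6, 7, 8, 9, 10, 16, 19, 20).

Steps most likely to fail

1. Step 3 (key cycloaddition). The 4,4-disubstituted diene may cycloadd sluggishly, the silyl group may transfer after the first C–C bond so that an open-chain Michael adduct results, or the enol ether may be lost on quench. The fallback replaces auxiliary control by catalyst control. It sets out from diene 3, which is combined with commercial 3-acryloyl-1,3-oxazolidin-2-one, FeBr3 (10 mol %), AgSbF6 (20 mol %) and a C2-symmetric diaryl-pybox ligand in CH2Cl2 at −70 °C (enantioselective Diels–Alder reaction under a cationic trivalent-iron Lewis acid, the ligand antipode being chosen for the 1R adduct). This should give the imide adduct 3-{[(1R)-2,2-dimethyl-4-[(triisopropylsilyl)oxy]cyclohex-3-en-1-yl]carbonyl}-1,3-oxazolidin-2-one F1, and LiBH4 reduction as in step 4 comes back to the route at alcohol 9.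

2. Step 7 (C1 prenylation). Proton transfer between the naked enolate and the product ketone may erode regiocontrol or cause double alkylation, O-alkylation may compete, and attack at the neopentyl enolate carbon may be slow. The fallback uses π-allyl palladium chemistry in place of SN2 alkylation. It sets out from enol ether 13: (Me2N)3S+ Me3SiF2− and allyl chloroformate should give, by fast O-acylation, allyl (4S)-3,3-dimethyl-4-(3-methylbut-2-en-1-yl)cyclohex-1-en-1-yl carbonate F2. Pd(PPh3)4 in THF then effects decarboxylative Tsuji allylation to (4S)-2-allyl-3,3-dimethyl-4-(3-methylbut-2-en-1-yl)cyclohexan-1-one F3. Cross-metathesis with 2-methylbut-2-ene (second-generation Grubbs catalyst) converts allyl into prenyl and comes back to the route at ketone 16.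

3. Step 16 (bridgehead alkylation). Vinylic C3 lithiation may compete, bridgehead metalation may be incomplete, or the hindered carbanion may cause elimination or SN2′ attack on the allylic bromide. The fallback installs the side chain before ring A is closed. It sets out from ketone 16: LiN(iPr)2 and then bromide 30 alkylate the kinetic C5 enolate to give (4R)-6-[(2E,4S)-4-[(tert-butyldimethylsilyl)oxy]-3,7-dimethylocta-2,6-dien-1-yl]-3,3-dimethyl-2,4-bis(3-methylbut-2-en-1-yl)cyclohexan-1-one F4. After base equilibration towards the all-equatorial isomer, TBSOTf and Et3N should give the tetrasubstituted enol ether tert-butyl({(4R)-2-[(2E,4S)-4-[(tert-butyldimethylsilyl)oxy]-3,7-dimethylocta-2,6-dien-1-yl]-5,5-dimethyl-4,6-bis(3-methylbut-2-en-1-yl)cyclohex-1-en-1-yl}oxy)dimethylsilane F5. Effenberger annulation with malonyl dichloride and aqueous KOH closes ring A with both bridgeheads quaternary to give (1R,5S,7R)-5-[(2E,4S)-4-[(tert-butyldimethylsilyl)oxy]-3,7-dimethylocta-2,6-dien-1-yl]-4-hydroxy-8,8-dimethyl-1,7-bis(3-methylbut-2-en-1-yl)bicyclo[3.3.1]non-3-ene-2,9-dione F6. Mitsunobu alkylation with 2-(trimethylsilyl)ethanol as in step 10 comes back to the route at 32. In this variant C5 is fixed in the first acylation, so its facial selectivity (acylation cis to C7–H) would have to be verified.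

Further compounds
F1 | step 3 | 3-{[(1R)-2,2-dimethyl-4-[(triisopropylsilyl)oxy]cyclohex-3-en-1-yl]carbonyl}-1,3-oxazolidin-2-one | O=C([C@@H]1CCC(O[Si](C(C)C)(C(C)C)C(C)C)=CC1(C)C)N1CCOC1=O
F2 | step 7 | allyl (4S)-3,3-dimethyl-4-(3-methylbut-2-en-1-yl)cyclohex-1-en-1-yl carbonate | CC(C)=CC[C@@H]1CCC(OC(=O)OCC=C)=CC1(C)C
F3 | step 7 | (4S)-2-allyl-3,3-dimethyl-4-(3-methylbut-2-en-1-yl)cyclohexan-1-one (C2 epimers) | CC(C)=CC[C@@H]1CCC(=O)C(CC=C)C1(C)C
F4 | step 16 | (4R)-6-[(2E,4S)-4-[(tert-butyldimethylsilyl)oxy]-3,7-dimethylocta-2,6-dien-1-yl]-3,3-dimethyl-2,4-bis(3-methylbut-2-en-1-yl)cyclohexan-1-one (C2 and C6 epimers) | CC(C)=CC[C@@H]1CC(C/C=C(\C)[C@@H](O[Si](C)(C)C(C)(C)C)CC=C(C)C)C(=O)C(CC=C(C)C)C1(C)C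
F5 | step 16 | tert-butyl({(4R)-2-[(2E,4S)-4-[(tert-butyldimethylsilyl)oxy]-3,7-dimethylocta-2,6-dien-1-yl]-5,5-dimethyl-4,6-bis(3-methylbut-2-en-1-yl)cyclohex-1-en-1-yl}oxy)dimethylsilane (C6 epimers) | CC(C)=CC[C@@H]1CC(C/C=C(\C)[C@@H](O[Si](C)(C)C(C)(C)C)CC=C(C)C)=C(O[Si](C)(C)C(C)(C)C)C(CC=C(C)C)C1(C)C
F6 | step 16 | (1R,5S,7R)-5-[(2E,4S)-4-[(tert-butyldimethylsilyl)oxy]-3,7-dimethylocta-2,6-dien-1-yl]-4-hydroxy-8,8-dimethyl-1,7-bis(3-methylbut-2-en-1-yl)bicyclo[3.3.1]non-3-ene-2,9-dione | CC(C)=CC[C@@H]1C[C@]2(C/C=C(\C)[C@@H](O[Si](C)(C)C(C)(C)C)CC=C(C)C)C(=O)[C@@](CC=C(C)C)(C(=O)C=C2O)C1(C)C
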